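In a one-step world the rate is proportional to c_partner. Look at a fixed conversion: a fixed amount has left the partner, so one percent more charged means more than one percent more left. The order in partner is then the charge over c_partner at the look, not 1.

the same everywhere: free catalyst 4.6 mM
- east: left-handed substrate 0.050 M; right-handed substrate 0.050 M; partner 0.15 M; protic impurity 0.030 M; run made earlier
- south-west: left-handed substrate 0.20 M; right-handed substrate 0.20 M; partner 0.15 M; protic impurity 0.030 M; run made earlier
- north-west: left-handed substrate 0.10 M; right-handed substrate 0.10 M; partner 0.075 M; protic impurity 0.030 M; run made earlier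
- flask: left-handed substrate 0.10 M; right-handed substrate 0.10 M; partner 0.150 M; protic impurity 0.0300 M

- east (time / h: left-handed product / %, left-handed substrate / %): 1.33: 8.5, 41.9; 3.00: 13.3, 36.1; 4.00: 14.9, 32.9; 6.00: 19.9, 29.7; 8.00: 26.2, 25.4; 10.0: 26.6, 21.5
- south-west (time / h: left-handed product / %, left-handed substrate / %): 0.833: 0.8, 46.7; 1.33: 2.6, 47.5; 2.00: 2.5, 45.8; 2.50: 3.7, 44.6; 4.00: 4.7, 42.5; 6.00: 9.0, 39.0; 10.0: 12.1, 38.2
- north-west (time / h: left-handed product / %, left-handed substrate / %): 2.00: 2.8, 45.8; 4.00: 5.5, 43.4; 6.00: 6.7, 40.2; 8.00: 9.0, 39.2; 10.0: 12.1, 38.3

(scatter of a reading: 1 percentage point)

- apparent order in partner when 20 % of the left-handed substrate and right-handed substrate together are converted (percent change of the rate of making left-handed product for one percent more partner charged)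

- free catalyst is single-handed; left-handed substrate and right-handed substrate are mirror images of each other, charged as a racemate, each of them at the stated concentration
- candidate steps: free catalyst + left-handed substrate <-> catalyst intermediate A; partner + free catalyst -> spent catalyst; free catalyst + right-handed substrate <-> catalyst intermediate B; partner + catalyst intermediate B -> free catalyst + right-handed product; partner + protic impurity -> quenched reagent; partner + catalyst intermediate A -> free catalyst + left-handed product
- what is bound to the catalyst counts as converted

Start with the slope. Over the first 6.00 h the readings give left-handed product a slope of 0.00332 M h⁻¹ in the east run and 0.00600 M h⁻¹ in the south-west run. The south-west run holds 4.00 times the substrate, and its slope reads 1.81 times the east one, so the slope grows less than the charge. At 10.0 h the south-west run reads 0.0484 M and the north-west run 0.0242 M, a ratio of 2.00, while their partner charges stand at 2.00 to each other and their substrate charges at 2.00. So I expect your flask, with the partner charge of those two runs and 0.10 M of each substrate, to run between the east and south-west slopes over the same hours and bend down as c_partner falls.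

Next comes the look. A conversion of 20 % of both substrates takes about 0.0400 M of partner, since up to 4.6 mM of it is bound to the catalyst and counts as converted. With no protic impurity reacted the ratio is 1.36; with its whole charge reacted, 1.88. I take half as reacted, which gives 1.58. This leverage, the partner charged over c_partner at the look, is what to carry.

Then the level. Partner is the limiting reagent: 0.120 M after impurity is less than the 0.200 M of substrate, so products should level near 60.0 %, above the look.

The forecast says 1.4, on the ground that “catalyst death and impurity loss per unit conversion do not depend on partner”. It takes the impurity loss near 0.01 M, and its number is lower than mine.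

The flask gives 1.6.

    free catalyst + left-handed substrate ⇌ catalyst intermediate A (K = 14.0 L mol⁻¹, k = 33.0 L mol⁻¹ min⁻¹)
    partner + free catalyst → spent catalyst (k = 0.0130 L mol⁻¹ min⁻¹)
    free catalyst + right-handed substrate ⇌ catalyst intermediate B (K = 13.0 L mol⁻¹, k = 18.0 L mol⁻¹ min⁻¹)
    partner + catalyst intermediate B → free catalyst + right-handed product (k = 0.210 L mol⁻¹ min⁻¹)
    partner + protic impurity → quenched reagent (k = 0.0230 L mol⁻¹ min⁻¹)
    partner + catalyst intermediate A → free catalyst + left-handed product (k = 0.490 L mol⁻¹ min⁻¹)

Watch partner. The look comes at 4.98 h. At 4.00 h the flask holds 68.6 % of its partner charge, with quenched reagent at 0.0148 M, so the leverage reads 1.46 there. At 8.00 h the flask holds 51.6 %, and the leverage reads 1.94.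

(The runs are simulated with constants of no real substance; noise was put on by code.)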